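**Retrosynthetic overview**
- The last bonds made are the eight O–H bonds (ether cleavage) and the exocyclic C3=CH double bond, which comes from dehydration of the carbinol formed from an indane-3-carbaldehyde and a 5-lithio-2,3-dihydrobenzofuran.
- The strategy rests on indane C1: it carries the cation-stabilising 4-oxyphenyl group and is bonded to C7a of the resorcinol ring C3a–C7a (oxygens on C5 and C7), a ring that hangs on C3 and is symmetric about that bond. C1–C7a is therefore cut as an intramolecular arylation of a p-alkoxybenzyl cation.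
- That cation is released from the anisyl–C(CO2Me) bond of a triaryl cyclopropane ester. Only the ring carbon with the lone 3,5-dimethoxyphenyl group survives, and it becomes C2.
- The cyclopropane comes from a Perkin-derived α-aryl cinnamate and a chiral 3,5-dimethoxybenzylsulfonium ylide, so the retained centre is the ylide carbon, the one the sulfonium group controls directly.
- Ring order: cyclopropane, then the indane five-membered ring (key step); separately the dihydrofuran ring by carbene C–H insertion; the two halves are joined last.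

Key step: step 5

Numbering used for the indanes: C1 carries the 4-oxyphenyl group, C2 the 3,5-dioxyphenyl group, C3 the one-carbon substituent, and C3a–C7a is the resorcinol ring.

Assumption: the sense of induction of the sulfonium salt of step 3 and of the dirhodium catalyst of step 12 is taken as written; if either proves opposite, the enantiomeric sulfide (both are accessible from the limonenes) or catalyst is used and nothing else changes.

**Route**

Step 1
Reactants: 1 4-methoxybenzaldehyde; 2 (3,5-dimethoxyphenyl)acetic acid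
Product: 3 (E)-2-(3,5-dimethoxyphenyl)-3-(4-methoxyphenyl)prop-2-enoic acid
Conditions: Ac2O, Et3N, 110 °C; then aq HCl
Reagents that add atoms: none
Why: Perkin condensation of the mixed-anhydride enolate of the arylacetic acid with the aldehyde should give the α-aryl cinnamic acid with the two aryl groups cis (E); no stereocentre forms, and the geometry is not critical because both alkene carbons become ring carbons that are cleaved in step 5.

Step 2
Reactants: 3 the acrylic acid
Product: 4 methyl (E)-2-(3,5-dimethoxyphenyl)-3-(4-methoxyphenyl)prop-2-enoate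
Conditions: MeI, K2CO3, DMF, rt
Reagents that add atoms: iodomethane, CI
Why: SN2 O-alkylation of the carboxylate gives the methyl ester without acid and without touching the alkene.

Step 3
Reactants: 5 3,5-dimethoxybenzyl bromide; 6 (1R,4R,5R)-isothiocineole (4,7,7-trimethyl-6-thiabicyclo[3.2.1]octane)
Product: 7 (1R,4R,5R)-6-(3,5-dimethoxybenzyl)-4,7,7-trimethyl-6-thiabicyclo[3.2.1]octan-6-ium trifluoromethanesulfonate
Conditions: LiOTf, CH2Cl2/H2O, rt
Reagents that add atoms: lithium trifluoromethanesulfonate, [Li+].[O-]S(=O)(=O)C(F)(F)F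
Why: S-alkylation (SN2) of the bicyclic thioether by the benzylic bromide is made irreversible by exchange of bromide for non-nucleophilic triflate, and should occur on the less hindered sulfur lone pair to give one sulfonium diastereomer.

Step 4
Reactants: 4 the methyl acrylate; 7 the sulfonium triflate
Product: 9 methyl (1S,2S,3S)-1,2-bis(3,5-dimethoxyphenyl)-3-(4-methoxyphenyl)cyclopropane-1-carboxylate, via sulfonium ylide 8 (not isolated)
Conditions: 7, KOtBu, THF, −78 °C; then 4, −78 °C → rt
Reagents that add atoms: none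
Why: Sulfonium ylide cyclopropanation (Michael-initiated ring closure of the Corey–Chaykovsky type) proceeds by conjugate addition of the semi-stabilised benzylide to the α-aryl cinnamate and 3-exo-tet displacement of the sulfide by the ester enolate; the bicyclic sulfonium group shields one face of the ylide carbon, which becomes C2 (S), the aryl groups on C2 and C3 should end up trans, and isomers differing only at C1 or C3 are no loss because those two centres are erased in step 5.

Step 5
Reactants: 9 the triaryl cyclopropane ester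
Product: 10 methyl (1S,2R,3S)-2-(3,5-dimethoxyphenyl)-5,7-dimethoxy-1-(4-methoxyphenyl)indane-3-carboxylate (all-trans)
Conditions: Sc(OTf)3 (10 mol %), (CH2Cl)2, 25 → 60 °C; then DBU (0.2 equiv), rt
Reagents that add atoms: none
Why: Sc(OTf)3 coordinates the ester carbonyl and heterolyses the one cyclopropane bond that joins a good donor carbon to the acceptor carbon, C3(4-methoxyphenyl)–C1(CO2Me), releasing ring strain to a p-methoxybenzyl cation and a scandium ester enolate conjugated with its own 3,5-dimethoxyphenyl ring. The closest known reaction type is the Lewis acid ring opening of aryl donor–acceptor cyclopropanes with intramolecular Friedel–Crafts trapping, and the closure itself is the cyclialkylation of a 1,3-diarylpropyl cation to a 1-arylindane; a single ester on an aryl-bearing carbon is a weaker acceptor than the usual diester, which the electron-rich donor and the strain of a fully substituted triaryl ring should offset. The five-membered ring closes when an ortho carbon of that ring (the two are equivalent, each ortho to one methoxy group and para to the other) attacks the cation, forming the indane C1–C7a bond in a cation–arene closure with the ipso–ortho bond inside the new ring (5-endo with respect to the arene), followed by rearomatisation and protonation of the enolate. Cyclopropane C2 is never broken and becomes indane C2; it controls the new C1 centre, the planar cation closing through the rotamer that holds the 4-methoxyphenyl group away from the C2 aryl group (1,2-trans, 1S), and the ester centre C3 is placed trans to C2 by the DBU equilibration (3S, removed later). The step needs cleavage of the anisyl–ester bond and not the bond to C2, which is secured because a meta-dimethoxyphenyl group stabilises a cation poorly, and it needs ring closure to outrun proton loss from the cation, which the adjacent doubly activated arene and the aprotic, non-basic medium should secure.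

Step 6
Reactants: 10 the indane ester
Product: 11 [(1S,2R,3S)-2-(3,5-dimethoxyphenyl)-5,7-dimethoxy-1-(4-methoxyphenyl)indan-3-yl]methanol
Conditions: LiAlH4, THF, 0 °C
Reagents that add atoms: none
Why: Hydride reduction of the ester gives the primary alcohol; the aryl methyl ethers and the ring centres are inert.

Step 7
Reactants: 11 the indanylmethanol
Product: 12 (1S,2R,3S)-2-(3,5-dimethoxyphenyl)-5,7-dimethoxy-1-(4-methoxyphenyl)indane-3-carbaldehyde
Conditions: Dess–Martin periodinane, pyridine, CH2Cl2, 0 °C → rt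
Reagents that add atoms: none
Why: Dess–Martin oxidation stops at the aldehyde under near-neutral conditions that cannot touch C1 or C2; epimerisation at C3 would be harmless because that centre becomes sp2 in step 15.

Step 8
Reactants: 13 5-bromo-2-hydroxybenzaldehyde; 14 4-methoxybenzyl chloride
Product: 15 5-bromo-2-[(4-methoxybenzyl)oxy]benzaldehyde
Conditions: K2CO3, DMF, 60 °C
Reagents that add atoms: none
Why: Williamson ether synthesis on the phenoxide installs the benzylic CH2 group that will become C2 of the dihydrofuran ring.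

Step 9
Reactants: 15 the aldehyde; 16 1-bromo-3,5-dimethoxybenzene
Product: 18 {5-bromo-2-[(4-methoxybenzyl)oxy]phenyl}(3,5-dimethoxyphenyl)methanol (racemic), via arylmagnesium bromide 17 (not isolated)
Conditions: 16, Mg, THF, reflux; then 15, THF, 0 °C; aq NH4Cl
Reagents that add atoms: none
Why: Grignard formation and 1,2-addition to the aldehyde; the aryl bromide of 15 does not exchange with an arylmagnesium halide at 0 °C, and the new centre is removed in the next step.

Step 10
Reactants: 18 the diaryl carbinol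
Product: 19 {5-bromo-2-[(4-methoxybenzyl)oxy]phenyl}(3,5-dimethoxyphenyl)methanone
Conditions: MnO2, CH2Cl2, rt
Reagents that add atoms: none
Why: MnO2 selectively oxidises the doubly benzylic alcohol to the benzophenone and leaves the benzyl ether alone.

Step 11
Reactants: 19 the ketone
Product: 20 the hydrazone of 19 (E/Z mixture)
Conditions: N2H4·H2O, AcOH (cat.), EtOH, reflux
Reagents that add atoms: hydrazine hydrate, NN.O
Why: Acid-catalysed condensation of hydrazine with the diaryl ketone gives the N-unsubstituted hydrazone needed for oxidation to the diazo compound.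

Step 12
Reactants: 20 the hydrazone
Product: 22 (2S,3R)-5-bromo-3-(3,5-dimethoxyphenyl)-2-(4-methoxyphenyl)-2,3-dihydro-1-benzofuran (cis), via diaryldiazomethane 21 (not isolated)
Conditions: MnO2, CH2Cl2, 0 °C, filter; then Rh2(R-PTAD)4 (dirhodium tetrakis[(R)-(1-adamantyl)(N-phthalimido)acetate], 1 mol %), CH2Cl2, 0 °C
Reagents that add atoms: none
Why: MnO2 dehydrogenates the hydrazone to the diaryldiazomethane, whose rhodium donor/donor carbene inserts into the neighbouring benzylic ether C–H bond (intramolecular 1,5 C–H insertion) to close the dihydrofuran ring; the chiral carboxylate ligands set C3 (R) and the concerted insertion delivers the cis ring (C2 S).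

Step 13
Reactants: 22 the cis-dihydrobenzofuran
Product: 23 (2R,3R)-5-bromo-3-(3,5-dimethoxyphenyl)-2-(4-methoxyphenyl)-2,3-dihydro-1-benzofuran (trans)
Conditions: TFA (10 vol %), CH2Cl2, 0 °C
Reagents that add atoms: none
Why: Acid-mediated epimerisation: reversible ionisation of the C2–O bond to the p-methoxybenzyl cation and reclosure by the phenol gives the thermodynamically preferred trans ring, while C3 is not involved and keeps its configuration, so C2 becomes R.

Step 14
Reactants: 23 the trans aryl bromide; 12 the indane aldehyde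
Product: 25 [(1S,2R,3S)-2-(3,5-dimethoxyphenyl)-5,7-dimethoxy-1-(4-methoxyphenyl)indan-3-yl][(2R,3R)-3-(3,5-dimethoxyphenyl)-2-(4-methoxyphenyl)-2,3-dihydro-1-benzofuran-5-yl]methanol (both carbinol epimers), via aryllithium 24 (not isolated)
Conditions: 23, n-BuLi, THF, −78 °C; then 12, −78 → −40 °C; aq NH4Cl
Reagents that add atoms: none
Why: Bromine–lithium exchange at −78 °C is far faster than deprotonation of the benzylic ring C–H bonds, and 1,2-addition of the aryllithium to the aldehyde gives the carbinol, whose new centre is lost in step 15.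

Step 15
Reactants: 25 the carbinol
Product: 26 (1S,2S)-2-(3,5-dimethoxyphenyl)-3-{(E)-[(2R,3R)-3-(3,5-dimethoxyphenyl)-2-(4-methoxyphenyl)-2,3-dihydro-1-benzofuran-5-yl]methylidene}-5,7-dimethoxy-1-(4-methoxyphenyl)indane
Conditions: p-TsOH·H2O (10 mol %), toluene, rt
Reagents that add atoms: none
Why: Acid-catalysed E1 dehydration: the carbinol ionises to a benzylic cation stabilised by the para ring oxygen of the dihydrobenzofuran, and loss of the only β-hydrogen (indane C3–H) gives the conjugated exocyclic alkene, E being favoured because the aryl group avoids the peri C4–H of the indane.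

Step 16
Reactants: 26 the octamethyl ether
Product: 27 (1S,2S)-2-(3,5-dihydroxyphenyl)-3-{(E)-[(2R,3R)-3-(3,5-dihydroxyphenyl)-2-(4-hydroxyphenyl)-2,3-dihydro-1-benzofuran-5-yl]methylidene}-1-(4-hydroxyphenyl)indane-5,7-diol (CNP0184753.1)
Conditions: BBr3, CH2Cl2, −78 °C → rt; then H2O, 0 °C
Reagents that add atoms: none
Why: Lewis acid cleavage of aryl methyl ethers (borane–ether complex, then SN2 attack of bromide on methyl) should free all eight phenols; the exocyclic styrene and the 2-aryl-dihydrobenzofuran are each of a type known to survive this reagent, and any opening of the dihydrofuran at C2 should reclose to the trans ring.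

**Compound list**
1 | 4-methoxybenzaldehyde | COc1ccc(C=O)cc1 | starting material
2 | (3,5-dimethoxyphenyl)acetic acid | COc1cc(CC(=O)O)cc(OC)c1 | starting material
3 | (E)-2-(3,5-dimethoxyphenyl)-3-(4-methoxyphenyl)prop-2-enoic acid | OC(=O)/C(=C/c1ccc(OC)cc1)c1cc(OC)cc(OC)c1 | intermediate
4 | methyl (E)-2-(3,5-dimethoxyphenyl)-3-(4-methoxyphenyl)prop-2-enoate | COC(=O)/C(=C/c1ccc(OC)cc1)c1cc(OC)cc(OC)c1 | intermediate
5 | 3,5-dimethoxybenzyl bromide | COc1cc(CBr)cc(OC)c1 | starting material
6 | (1R,4R,5R)-isothiocineole | C[C@@H]1CC[C@@H]2C[C@H]1SC2(C)C | starting material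
7 | (1R,4R,5R)-6-(3,5-dimethoxybenzyl)-4,7,7-trimethyl-6-thiabicyclo[3.2.1]octan-6-ium trifluoromethanesulfonate (sulfur configuration not specified) | C[C@@H]1CC[C@@H]2C[C@H]1[S+](Cc1cc(OC)cc(OC)c1)C2(C)C.[O-]S(=O)(=O)C(F)(F)F | intermediate
8 | sulfonium (3,5-dimethoxyphenyl)methylide derived from 7 | C[C@@H]1CC[C@@H]2C[C@H]1[S+]([CH-]c1cc(OC)cc(OC)c1)C2(C)C | intermediate (not isolated)
9 | methyl (1S,2S,3S)-1,2-bis(3,5-dimethoxyphenyl)-3-(4-methoxyphenyl)cyclopropane-1-carboxylate | COC(=O)[C@@]1(c2cc(OC)cc(OC)c2)[C@H](c2ccc(OC)cc2)[C@H]1c1cc(OC)cc(OC)c1 | intermediate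
10 | methyl (1S,2R,3S)-2-(3,5-dimethoxyphenyl)-5,7-dimethoxy-1-(4-methoxyphenyl)indane-3-carboxylate | COc1ccc([C@H]2c3c(OC)cc(OC)cc3[C@@H](C(=O)OC)[C@@H]2c2cc(OC)cc(OC)c2)cc1 | intermediate
11 | [(1S,2R,3S)-2-(3,5-dimethoxyphenyl)-5,7-dimethoxy-1-(4-methoxyphenyl)indan-3-yl]methanol | COc1ccc([C@H]2c3c(OC)cc(OC)cc3[C@@H](CO)[C@@H]2c2cc(OC)cc(OC)c2)cc1 | intermediate
12 | (1S,2R,3S)-2-(3,5-dimethoxyphenyl)-5,7-dimethoxy-1-(4-methoxyphenyl)indane-3-carbaldehyde | COc1ccc([C@H]2c3c(OC)cc(OC)cc3[C@@H](C=O)[C@@H]2c2cc(OC)cc(OC)c2)cc1 | intermediate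
13 | 5-bromo-2-hydroxybenzaldehyde | O=Cc1cc(Br)ccc1O | starting material
14 | 4-methoxybenzyl chloride | COc1ccc(CCl)cc1 | starting material
15 | 5-bromo-2-[(4-methoxybenzyl)oxy]benzaldehyde | COc1ccc(COc2ccc(Br)cc2C=O)cc1 | intermediate
16 | 1-bromo-3,5-dimethoxybenzene | COc1cc(Br)cc(OC)c1 | starting material
17 | (3,5-dimethoxyphenyl)magnesium bromide | COc1cc([Mg]Br)cc(OC)c1 | intermediate (not isolated)
18 | {5-bromo-2-[(4-methoxybenzyl)oxy]phenyl}(3,5-dimethoxyphenyl)methanol (racemic) | COc1ccc(COc2ccc(Br)cc2C(O)c2cc(OC)cc(OC)c2)cc1 | intermediate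
19 | {5-bromo-2-[(4-methoxybenzyl)oxy]phenyl}(3,5-dimethoxyphenyl)methanone | COc1ccc(COc2ccc(Br)cc2C(=O)c2cc(OC)cc(OC)c2)cc1 | intermediate
20 | hydrazone of 19 | COc1ccc(COc2ccc(Br)cc2C(=NN)c2cc(OC)cc(OC)c2)cc1 | intermediate
21 | 4-bromo-2-[diazo(3,5-dimethoxyphenyl)methyl]-1-[(4-methoxybenzyl)oxy]benzene | COc1ccc(COc2ccc(Br)cc2C(=[N+]=[N-])c2cc(OC)cc(OC)c2)cc1 | intermediate (not isolated)
22 | (2S,3R)-5-bromo-3-(3,5-dimethoxyphenyl)-2-(4-methoxyphenyl)-2,3-dihydro-1-benzofuran (cis) | Brc1ccc2c(c1)[C@@H](c1cc(OC)cc(OC)c1)[C@@H](c1ccc(OC)cc1)O2 | intermediate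
23 | (2R,3R)-5-bromo-3-(3,5-dimethoxyphenyl)-2-(4-methoxyphenyl)-2,3-dihydro-1-benzofuran (trans) | Brc1ccc2c(c1)[C@@H](c1cc(OC)cc(OC)c1)[C@H](c1ccc(OC)cc1)O2 | intermediate
24 | [(2R,3R)-3-(3,5-dimethoxyphenyl)-2-(4-methoxyphenyl)-2,3-dihydro-1-benzofuran-5-yl]lithium | [Li]c1ccc2c(c1)[C@@H](c1cc(OC)cc(OC)c1)[C@H](c1ccc(OC)cc1)O2 | intermediate (not isolated)
25 | [(1S,2R,3S)-2-(3,5-dimethoxyphenyl)-5,7-dimethoxy-1-(4-methoxyphenyl)indan-3-yl][(2R,3R)-3-(3,5-dimethoxyphenyl)-2-(4-methoxyphenyl)-2,3-dihydro-1-benzofuran-5-yl]methanol (carbinol epimers) | COc1ccc([C@H]2c3c(OC)cc(OC)cc3[C@@H](C(O)c3ccc4c(c3)[C@@H](c3cc(OC)cc(OC)c3)[C@H](c3ccc(OC)cc3)O4)[C@@H]2c2cc(OC)cc(OC)c2)cc1 | intermediate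
26 | (1S,2S)-2-(3,5-dimethoxyphenyl)-3-{(E)-[(2R,3R)-3-(3,5-dimethoxyphenyl)-2-(4-methoxyphenyl)-2,3-dihydro-1-benzofuran-5-yl]methylidene}-5,7-dimethoxy-1-(4-methoxyphenyl)indane | COc1ccc([C@H]2c3c(OC)cc(OC)cc3/C(=C/c3ccc4c(c3)[C@@H](c3cc(OC)cc(OC)c3)[C@H](c3ccc(OC)cc3)O4)[C@@H]2c2cc(OC)cc(OC)c2)cc1 | intermediate
27 | (1S,2S)-2-(3,5-dihydroxyphenyl)-3-{(E)-[(2R,3R)-3-(3,5-dihydroxyphenyl)-2-(4-hydroxyphenyl)-2,3-dihydro-1-benzofuran-5-yl]methylidene}-1-(4-hydroxyphenyl)indane-5,7-diol | Oc1ccc([C@H]2c3c(O)cc(O)cc3/C(=C/c3ccc4c(c3)[C@@H](c3cc(O)cc(O)c3)[C@H](c3ccc(O)cc3)O4)[C@@H]2c2cc(O)cc(O)c2)cc1 | target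

**Step count**
Total step count: 16. Longest linear sequence: 9 steps (steps 1, 2, 4, 5, 6, 7, 14, 15, 16; the benzofuran branch, steps 8–13 followed by 14–16, is equally long).

**Steps most likely to fail**

Step 5. Ionisation of the cyclopropane may be slow with only one ester on the acceptor carbon, and proton loss from the benzylic cation to a ring-opened alkene may compete with ring closure; re-protonation of that alkene would erode the configuration at C2. The fallback sets out from cyclopropane 9 and comes back at aldehyde 12; it strengthens the acceptor before the ring is opened. LiAlH4 reduction of 9 should give [(1S,2S,3S)-1,2-bis(3,5-dimethoxyphenyl)-3-(4-methoxyphenyl)cyclopropyl]methanol F3, and Dess–Martin oxidation should give (1S,2S,3S)-1,2-bis(3,5-dimethoxyphenyl)-3-(4-methoxyphenyl)cyclopropane-1-carbaldehyde F4. A formyl group is a much stronger acceptor than an ester, so SnCl4 or Sc(OTf)3 in CH2Cl2 at −78 → 0 °C should open the same bond and close the indane ring to 12 directly, by the known Lewis acid ring opening of formyl- and acyl-substituted donor–acceptor cyclopropanes with arene trapping.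

Step 4. Conjugate addition of a bulky semi-stabilised ylide to a trisubstituted, donor-substituted acrylate may be slow, the ylide may rearrange instead, and control of the ylide face may be incomplete. The fallback sets out from acrylate 4 and bromide 5 and comes back at cyclopropane 9; it replaces asymmetric induction by resolution. Bromide 5 is quaternised with tetrahydrothiophene (acetone, rt) to 1-(3,5-dimethoxybenzyl)tetrahydrothiophen-1-ium bromide F1. Its small achiral ylide (KOtBu, THF, or 50 % NaOH/CH2Cl2 under phase transfer) should cyclopropanate 4 to racemic methyl (1RS,2RS,3RS)-1,2-bis(3,5-dimethoxyphenyl)-3-(4-methoxyphenyl)cyclopropane-1-carboxylate F2. The (1S,2S,3S) enantiomer 9 is then taken from F2 by preparative chromatography on a chiral stationary phase.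

Step 16. Lewis acid exposure during eight ether cleavages may move the exocyclic double bond into the indane ring (which destroys C2), trigger cation cyclisation onto a neighbouring aryl ring, or open the dihydrofuran ring without clean reclosure. The fallback sets out from indane ester 10 and bromide 23 and comes back at target 27; it removes the methyl groups before the sensitive alkene exists and finishes with fluoride.
- Indane half: BBr3 on 10 (CH2Cl2, then MeOH work-up to restore the methyl ester) should give methyl (1S,2R,3S)-2-(3,5-dihydroxyphenyl)-5,7-dihydroxy-1-(4-hydroxyphenyl)indane-3-carboxylate F5. TBSOTf and 2,6-lutidine should give its pentakis(tert-butyldimethylsilyl) ether F6. i-Bu2AlH (CH2Cl2, −78 → 0 °C) should give the penta-silylated indan-3-ylmethanol F7, and Dess–Martin oxidation the penta-silylated indane-3-carbaldehyde F8.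
- Benzofuran half: BBr3 on 23 should give (2R,3R)-5-bromo-3-(3,5-dihydroxyphenyl)-2-(4-hydroxyphenyl)-2,3-dihydro-1-benzofuran F9, and silylation its tris(tert-butyldimethylsilyl) ether F10.
- Union: bromine–lithium exchange on F10 (n-BuLi, THF, −78 °C) and addition to F8 should give the octa-silylated carbinol F11. Catalytic p-TsOH in toluene should dehydrate it to the octa-silylated E-benzylidene compound F12. TBAF buffered with AcOH (THF, 0 °C) should then release 27 without any Lewis acid.

**Further compounds**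
F1 | step 4 | 1-(3,5-dimethoxybenzyl)tetrahydrothiophen-1-ium bromide | COc1cc(C[S+]2CCCC2)cc(OC)c1.[Br-]
F2 | step 4 | racemic methyl (1RS,2RS,3RS)-1,2-bis(3,5-dimethoxyphenyl)-3-(4-methoxyphenyl)cyclopropane-1-carboxylate (one enantiomer drawn) | COC(=O)[C@@]1(c2cc(OC)cc(OC)c2)[C@H](c2ccc(OC)cc2)[C@H]1c1cc(OC)cc(OC)c1
F3 | step 5 | [(1S,2S,3S)-1,2-bis(3,5-dimethoxyphenyl)-3-(4-methoxyphenyl)cyclopropyl]methanol | OC[C@@]1(c2cc(OC)cc(OC)c2)[C@H](c2ccc(OC)cc2)[C@H]1c1cc(OC)cc(OC)c1
F4 | step 5 | (1S,2S,3S)-1,2-bis(3,5-dimethoxyphenyl)-3-(4-methoxyphenyl)cyclopropane-1-carbaldehyde | O=C[C@@]1(c2cc(OC)cc(OC)c2)[C@H](c2ccc(OC)cc2)[C@H]1c1cc(OC)cc(OC)c1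
F5 | step 16 | methyl (1S,2R,3S)-2-(3,5-dihydroxyphenyl)-5,7-dihydroxy-1-(4-hydroxyphenyl)indane-3-carboxylate | Oc1ccc([C@H]2c3c(O)cc(O)cc3[C@@H](C(=O)OC)[C@@H]2c2cc(O)cc(O)c2)cc1
F6 | step 16 | pentakis(tert-butyldimethylsilyl) ether of F5 | CC(C)(C)[Si](C)(C)Oc1ccc([C@H]2c3c(O[Si](C)(C)C(C)(C)C)cc(O[Si](C)(C)C(C)(C)C)cc3[C@@H](C(=O)OC)[C@@H]2c2cc(O[Si](C)(C)C(C)(C)C)cc(O[Si](C)(C)C(C)(C)C)c2)cc1
F7 | step 16 | penta-silylated [(1S,2R,3S)-indan-3-yl]methanol corresponding to F6 | CC(C)(C)[Si](C)(C)Oc1ccc([C@H]2c3c(O[Si](C)(C)C(C)(C)C)cc(O[Si](C)(C)C(C)(C)C)cc3[C@@H](CO)[C@@H]2c2cc(O[Si](C)(C)C(C)(C)C)cc(O[Si](C)(C)C(C)(C)C)c2)cc1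
F8 | step 16 | penta-silylated (1S,2R,3S)-indane-3-carbaldehyde corresponding to F6 | CC(C)(C)[Si](C)(C)Oc1ccc([C@H]2c3c(O[Si](C)(C)C(C)(C)C)cc(O[Si](C)(C)C(C)(C)C)cc3[C@@H](C=O)[C@@H]2c2cc(O[Si](C)(C)C(C)(C)C)cc(O[Si](C)(C)C(C)(C)C)c2)cc1
F9 | step 16 | (2R,3R)-5-bromo-3-(3,5-dihydroxyphenyl)-2-(4-hydroxyphenyl)-2,3-dihydro-1-benzofuran | Brc1ccc2c(c1)[C@@H](c1cc(O)cc(O)c1)[C@H](c1ccc(O)cc1)O2
F10 | step 16 | tris(tert-butyldimethylsilyl) ether of F9 | Brc1ccc2c(c1)[C@@H](c1cc(O[Si](C)(C)C(C)(C)C)cc(O[Si](C)(C)C(C)(C)C)c1)[C@H](c1ccc(O[Si](C)(C)C(C)(C)C)cc1)O2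
F11 | step 16 | octa-silylated carbinol from F8 and lithiated F10 (carbinol epimers) | CC(C)(C)[Si](C)(C)Oc1ccc([C@H]2c3c(O[Si](C)(C)C(C)(C)C)cc(O[Si](C)(C)C(C)(C)C)cc3[C@@H](C(O)c3ccc4c(c3)[C@@H](c3cc(O[Si](C)(C)C(C)(C)C)cc(O[Si](C)(C)C(C)(C)C)c3)[C@H](c3ccc(O[Si](C)(C)C(C)(C)C)cc3)O4)[C@@H]2c2cc(O[Si](C)(C)C(C)(C)C)cc(O[Si](C)(C)C(C)(C)C)c2)cc1
F12 | step 16 | octakis(tert-butyldimethylsilyl) ether of 27 | CC(C)(C)[Si](C)(C)Oc1ccc([C@H]2c3c(O[Si](C)(C)C(C)(C)C)cc(O[Si](C)(C)C(C)(C)C)cc3/C(=C/c3ccc4c(c3)[C@@H](c3cc(O[Si](C)(C)C(C)(C)C)cc(O[Si](C)(C)C(C)(C)C)c3)[C@H](c3ccc(O[Si](C)(C)C(C)(C)C)cc3)O4)[C@@H]2c2cc(O[Si](C)(C)C(C)(C)C)cc(O[Si](C)(C)C(C)(C)C)c2)cc1
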